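The earlier runs and the new flask were generated by integration on assumed constants, noise included.

Double product cannot account for the gap in the gamma run. First product reads 74.6 % at 1.00 min, so 25 percentage points of the charge is missing, and its later fall, 0.158 /min between 2.00 min and 4.00 min, takes 14.6 % in that time. A second form sharing the material fits these readings, and the isomer of the product is the candidate.

in all of them: starting material 0.0010 M
- beta: partner 1.1 equiv; run made earlier
- gamma: partner 3.9 equiv; run made earlier
- Wednesday's: partner 1.00 equiv; time 8.0 min
- Friday's: partner 2.00 equiv; time 8.0 min
- Monday's: partner 2.50 equiv; time 8.0 min

| run | time / min | first product / % |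
|---|---|---|
| beta | 0.833 | 59.5 |
| beta | 1.50 | 67.5 |
| beta | 2.50 | 74.1 |
| beta | 3.00 | 74.8 |
| beta | 4.00 | 76.6 |
| gamma | 0.333 | 75.6 |
| gamma | 1.00 | 74.6 |
| gamma | 2.00 | 63.4 |
| gamma | 3.00 | 54.7 |
| gamma | 4.00 | 46.2 |

(readings scatter by 0.5 percentage points)

- final first product, as a percentage of the starting material charged, for each flask in turn (Wednesday's, Friday's, Monday's)

- steps thought possible: starting material + partner -> first product; partner + first product -> double product; first product <-> isomer of the product

1. Call the pool c(first product) + c(isomer of the product). Running the gamma fall back to zero time gives first product a share of the pool of 87.0 %. Objection: that assumes a constant share. But the same line gives 74.3 % at 1.00 min, and the reading is 74.6 %, so the line stands at that reading too.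

2. Dividing the fall by the partner left after the first addition gives 0.0546 /min per equivalent. Objection: double product also uses partner. At 3.00 min the pool is down to 62.9 %, which leaves 2.53 equivalents of partner. The better figure is 0.0626 /min, the loss constant: pool lost per minute, per unit of pool and per equivalent of partner left. The gamma run and the new flasks are charged with 0.0010 M of starting material, so equivalents compare directly.

3. Once starting material is used, partner left equals the pool plus the charge minus 2 equivalents. For Friday's flask this reckons a pool of 66.6 %, and so first product at 57.9 %. For Monday's flask it reckons a pool of 54.0 %, and so first product at 47.0 %. Objection: the pool fills over the first minutes, not at zero time, so both figures lean low.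

4. Wednesday's flask has 1.00 equiv of partner, and the balance of step 3 is not applied to it, since that balance starts from starting material used. The beta run, with 1.1 equiv of partner, reads 76.6 % at 4.00 min, and the reckoning here takes that reading for Wednesday's flask.

5. The forecast gives 73 %, 58 % and 48 %, resting on “a quick first product/isomer equilibrium”. For Wednesday's flask it stands below the reckoning here, and for Monday's flask above it.

The flasks give 77.3 %, 59.0 % and 47.8 %, within the forecast's margin.

    starting material + partner → first product (k = 35.0 /M/s)
    partner + first product → double product (k = 1.20 /M/s)
    first product ⇌ isomer of the product (K = 0.130, k = 0.0720 /s)

In Friday's flask, first product has a half-life of 4.8 min toward double product at the charged concentrations, shorter than the 8.0 min of the run; the loss constant gives the pool 5.54 min on the same footing, and the pool stands at 66.6 % after 8.00 min, against 66.6 % reckoned. In Monday's flask the same constant gave 54.0 %, and first product and isomer of the product together stand at 54.0 % after 8.00 min.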